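## Retrosynthetic overview
1. The target comes from a tert-butyl ester/TBS ether precursor by one acid deprotection. The Z-olefin of the side chain is made by Z-selective cross-metathesis of a C10 dec-9-enoate with oct-7-en-1-ol. The C12 aldehyde comes from a C12–Bpin group carried as a masked hydroxyl.
2. The C10 endo alcohol comes from exo-face 1,2-reduction of a cedr-8-en-10-one. The C11 CH2 comes from tosylhydrazone reduction of a 10,11-diketone.
3. Key disconnection (C1–C5 and C6–C7): oxidative dearomatisation of a 2-alkyl-resorcinol monosilyl ether. Trivalent iodine turns the normally nucleophilic phenol ortho carbon C1 into an enolonium-type electrophile, which the nucleophilic trisubstituted alkene attacks in a cationic [5+2].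
4. Ring order: the six-membered ring is the purchased arene. Ring A (C1–C5) and ring B (C1, C5, C6, C7, C11) close together in the key step.
5. The phenol comes from a cobalt-catalysed asymmetric hydroboration, which sets C2 (the only catalyst-set centre). Its alkene comes from a Suzuki union of a bromoresorcylate with the enol triflate of allylically oxidised 6-methylhept-5-en-2-one.

Catalyst and notation: the enantiomer of the cobalt ligand is chosen to give the (S)-boronate. Cedrane numbering is C1 quaternary bridgehead, C2 (bears C12), C3, C4, C5, C6 (bears C13 and C14), C7 bridgehead CH, C8 (bears C15), C9, C10, C11 one-carbon bridge. On C5/C6, exo means the side of C11. On C10, endo means the side of the C5–C6 bridge. TBSO = tert-butyldimethylsilyloxy, TIPSO = triisopropylsilyloxy, Bpin = 4,4,5,5-tetramethyl-1,3,2-dioxaborolan-2-yl.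

## Route

Step 1
Reactants: 1 6-methylhept-5-en-2-one
Product: 2 (5E)-7-hydroxy-6-methylhept-5-en-2-one
Conditions: SeO2 (0.3 equiv), t-BuOOH (2.5 equiv), CH2Cl2, 0 °C to rt
Reagents that add atoms: tert-butyl hydroperoxide, CC(C)(C)OO (net oxygen source); selenium dioxide, O=[Se]=O (oxygen carrier)
Why: Riley allylic oxidation (ene reaction then [2,3]-shift) oxidises the methyl group trans to the chain of a trisubstituted alkene, giving the E-allylic alcohol, and the ketone is untouched at room temperature.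

Step 2
Reactants: 2 (5E)-7-hydroxy-6-methylhept-5-en-2-one
Product: 3 (5E)-7-(TBSO)-6-methylhept-5-en-2-one
Conditions: TBSCl, imidazole, DMF, rt
Reagents that add atoms: tert-butyldimethylsilyl chloride, C[Si](C)(Cl)C(C)(C)C
Why: Standard silylation of a primary allylic alcohol, which keeps the alkene electron-rich and the oxygen non-nucleophilic for the key step.

Step 3
Reactants: 3 (5E)-7-(TBSO)-6-methylhept-5-en-2-one
Product: 5 (5E)-7-(TBSO)-6-methylhepta-1,5-dien-2-yl trifluoromethanesulfonate, via potassium enolate 4 (not isolated)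
Conditions: KHMDS, THF, −78 °C; then PhNTf2, −78 to 0 °C
Reagents that add atoms: N-phenylbis(trifluoromethanesulfonimide), O=S(=O)(N(c1ccccc1)S(=O)(=O)C(F)(F)F)C(F)(F)F; potassium hexamethyldisilazide, [K+].C[Si](C)(C)[N-][Si](C)(C)C (potassium of 4 only)
Why: Kinetic deprotonation of a methyl ketone by a bulky amide takes place at CH3, and O-triflation of that enolate gives the terminal enol triflate.

Step 4
Reactants: 6 4-bromo-3,5-dihydroxybenzoic acid
Product: 7 tert-butyl 4-bromo-3,5-dihydroxybenzoate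
Conditions: Me2NCH(Ot-Bu)2 (3 equiv), toluene, 80 °C
Reagents that add atoms: N,N-dimethylformamide di-tert-butyl acetal, CN(C)C(OC(C)(C)C)OC(C)(C)C
Why: Amide-acetal esterification alkylates the carboxylate much faster than the phenols and installs an ester that is cleaved at the end without touching the C10 ester.

Step 5
Reactants: 7 tert-butyl 4-bromo-3,5-dihydroxybenzoate
Product: 8 tert-butyl 4-bromo-3-hydroxy-5-(TIPSO)benzoate
Conditions: TIPSCl (1.0 equiv), imidazole, DMF, 0 °C; recovered 7 recycled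
Reagents that add atoms: triisopropylsilyl chloride, CC(C)[Si](Cl)(C(C)C)C(C)C
Why: Monosilylation of the symmetric diol leaves one phenol to be oxidised (future C11) and puts a bulky cation-terminating group on the other oxygen (future O10).

Step 6
Reactants: 5 (5E)-7-(TBSO)-6-methylhepta-1,5-dien-2-yl trifluoromethanesulfonate; 8 tert-butyl 4-bromo-3-hydroxy-5-(TIPSO)benzoate
Product: 10 tert-butyl 4-[(5E)-7-(TBSO)-6-methylhepta-1,5-dien-2-yl]-3-hydroxy-5-(TIPSO)benzoate, via alkenyl pinacol boronate 9 (not isolated)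
Conditions: B2pin2, PdCl2(PPh3)2 (3 mol %), PPh3, KOPh, toluene, 50 °C; then 8, Pd(OAc)2 (3 mol %), SPhos, K3PO4, H2O (5 equiv), 80 °C
Reagents that add atoms: bis(pinacolato)diboron, CC1(C)OB(OC1(C)C)B1OC(C)(C)C(C)(C)O1 (boron group of 9 only)
Why: One-pot Miyaura borylation and Suzuki–Miyaura coupling, in which the bulky biaryl phosphine on zerovalent palladium allows coupling at the doubly ortho-substituted bromide and fixes the aryl group on the internal alkene carbon (C2).

Step 7
Reactants: 10 tert-butyl 4-[(5E)-7-(TBSO)-6-methylhepta-1,5-dien-2-yl]-3-hydroxy-5-(TIPSO)benzoate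
Product: 12 tert-butyl 4-[(2S,5E)-7-(TBSO)-6-methyl-1-(Bpin)hept-5-en-2-yl]-3-hydroxy-5-(TIPSO)benzoate, via O-boryl boronate 11 (not isolated)
Conditions: CoCl2·L* (2 mol %; L* = 2-(4-tert-butyl-4,5-dihydrooxazol-2-yl)-6-[1-(2,6-diisopropylphenylimino)ethyl]pyridine of the appropriate handedness), NaBHEt3 (6 mol %), HBpin (2.3 equiv), THF, rt; aqueous work-up
Reagents that add atoms: pinacolborane, [H]B1OC(C)(C)C(C)(C)O1
Why: Cobalt-catalysed enantioselective anti-Markovnikov hydroboration of a 1,1-disubstituted aryl alkene sets C2 by catalyst control of the alkene face, leaves the trisubstituted alkene alone, and the phenol is masked in passing as its borate and freed on work-up.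

Step 8
Reactants: 12 tert-butyl 4-[(2S,5E)-7-(TBSO)-6-methyl-1-(Bpin)hept-5-en-2-yl]-3-hydroxy-5-(TIPSO)benzoate
Product: 14 tert-butyl 13-(TBSO)-12-(Bpin)-10,11-dioxocedr-8-en-15-oate (C12 syn to C11; H5 endo; C14 exo; C13 endo), via aryloxyiodane 13 (not isolated)
Conditions: PhI(OAc)2 (1.1 equiv), (CF3)2CHOH, 0.01 M, −10 to 0 °C, 30 min
Reagents that add atoms: (diacetoxyiodo)benzene, CC(=O)OI(OC(C)=O)c1ccccc1 (in 13 only)
Why: Oxidative-dearomatisation-induced cationic [5+2] cycloaddition, in which O–I heterolysis of 13 makes phenol ortho carbon C1 an enolonium-type electrophile that the C5=C6 alkene attacks, C7 (activated through the C10 silyl dienol ether) closes onto C6, and transfer of TIPS from O10 to acetate ends the cascade; the three-atom tether forces C4 exo and H5 endo, suprafacial addition to the E-alkene puts CH3 exo and CH2OTBS endo on C6, and allylic strain (benzylic H beside the bulky OTIPS, CH2Bpin beside the small C11 oxygen) picks the arene face so that C12 ends syn to C11.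

Step 9
Reactants: 14 tert-butyl 13-(TBSO)-12-(Bpin)-10,11-dioxocedr-8-en-15-oate
Product: 16 tert-butyl 13-(TBSO)-12-(Bpin)-10-oxocedr-8-en-15-oate, via C11 tosylhydrazone 15 (not isolated)
Conditions: TsNHNH2 (1.1 equiv), PPTS (5 mol %), CHCl3, 45 °C; −10 °C, catecholborane (3 equiv); NaOAc·3H2O, reflux
Reagents that add atoms: p-toluenesulfonyl hydrazide, Cc1ccc(cc1)S(=O)(=O)NN (in 15 only)
Why: Tosylhydrazone reduction (mild variant of the Caglioti deoxygenation), in which the strained non-conjugated bridge ketone condenses ahead of the hindered s-trans enone, catecholborane adds hydride to C=N but not to s-trans enones or enoates, and loss of sulfinate and N2 leaves CH2 without touching a stereocentre.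

Step 10
Reactants: 16 tert-butyl 13-(TBSO)-12-(Bpin)-10-oxocedr-8-en-15-oate
Product: 17 tert-butyl 10-endo-hydroxy-13-(TBSO)-12-(Bpin)cedr-8-en-15-oate
Conditions: NaBH4, CeCl3·7H2O, MeOH, −78 to −40 °C
Reagents that add atoms: none
Why: Luche 1,2-reduction, in which hydride arrives axially from the exo face (the side of C11) because the endo face is closed by the C5–C6 bridge with H5 and the endo CH2OTBS, so the C10 hydroxyl ends endo as in the target.

Step 11
Reactants: 17 tert-butyl 10-endo-hydroxy-13-(TBSO)-12-(Bpin)cedr-8-en-15-oate; 18 dec-9-enoic acid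
Product: 20 tert-butyl 10-endo-(dec-9-enoyloxy)-13-(TBSO)-12-(Bpin)cedr-8-en-15-oate, via mixed anhydride 19 (not isolated)
Conditions: 18, 2,4,6-Cl3C6H2COCl, Et3N, THF, rt; then 17, DMAP, toluene, 40 °C
Reagents that add atoms: 2,4,6-trichlorobenzoyl chloride, O=C(Cl)c1c(Cl)cc(Cl)cc1Cl (in 19 only)
Why: Yamaguchi esterification acylates hindered secondary alcohols through the acylpyridinium ion with retention at C10, and 17 carries only this one free hydroxyl.

Step 12
Reactants: 20 tert-butyl 10-endo-(dec-9-enoyloxy)-13-(TBSO)-12-(Bpin)cedr-8-en-15-oate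
Product: 21 tert-butyl 10-endo-(dec-9-enoyloxy)-12-hydroxy-13-(TBSO)cedr-8-en-15-oate
Conditions: NaBO3·4H2O (4 equiv), THF/H2O 1:1, rt
Reagents that add atoms: sodium perborate, [Na+].[O-]OB=O
Why: Perborate oxidation of the alkyl boronate (1,2-shift of carbon from boron to oxygen) is nearly neutral, so the esters, the terminal alkene and the hindered enoate survive and C2 is not touched.

Step 13
Reactants: 21 tert-butyl 10-endo-(dec-9-enoyloxy)-12-hydroxy-13-(TBSO)cedr-8-en-15-oate
Product: 22 tert-butyl 10-endo-(dec-9-enoyloxy)-12-oxo-13-(TBSO)cedr-8-en-15-oate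
Conditions: Dess–Martin periodinane (1.3 equiv), CH2Cl2, 0 °C to rt
Reagents that add atoms: none
Why: Dess–Martin oxidation of the only free alcohol gives the aldehyde under non-basic conditions, so the C2 centre alpha to it is kept.

Step 14
Reactants: 22 tert-butyl 10-endo-(dec-9-enoyloxy)-12-oxo-13-(TBSO)cedr-8-en-15-oate; 23 oct-7-en-1-ol
Product: 24 tert-butyl 10-endo-[(9Z)-16-hydroxyhexadec-9-enoyloxy]-12-oxo-13-(TBSO)cedr-8-en-15-oate
Conditions: 23 (5 equiv), [Ru(NO3)(=CH-C6H4-2-Oi-Pr)(C^NHC)] (5 mol %; C^NHC = cyclometalated 1-(adamantan-1-yl)-3-(2,6-diisopropylphenyl)imidazolidin-2-ylidene), THF, 35 °C, static vacuum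
Reagents that add atoms: none
Why: Z-selective olefin cross-metathesis of two unhindered terminal alkenes, in which the cyclometalated catalyst forces a side-bound all-syn metallacyclobutane that gives the cis alkene, and the trisubstituted enoate is inert to it.

Step 15
Reactants: 24 tert-butyl 10-endo-[(9Z)-16-hydroxyhexadec-9-enoyloxy]-12-oxo-13-(TBSO)cedr-8-en-15-oate
Product: 25 target CNP0148862.2
Conditions: CF3CO2H/CH2Cl2/H2O 10:10:1, 0 °C to rt
Reagents that add atoms: none
Why: Acidolysis removes the tert-butyl ester (loss of isobutene) and the primary TBS ether in one operation, while the C10 allylic ester stays because its cation would be conjugated to the C15 carboxyl, and no stereocentre is touched.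

## Compound list
1 | 6-methylhept-5-en-2-one | CC(=O)CCC=C(C)C | starting material
2 | (5E)-7-hydroxy-6-methylhept-5-en-2-one | CC(=O)CC/C=C(\C)CO | intermediate
3 | (5E)-7-(tert-butyldimethylsilyloxy)-6-methylhept-5-en-2-one | CC(=O)CC/C=C(\C)CO[Si](C)(C)C(C)(C)C | intermediate
4 | potassium (5E)-7-(tert-butyldimethylsilyloxy)-6-methylhepta-1,5-dien-2-olate (kinetic enolate, not isolated) | [K+].[O-]C(=C)CC/C=C(\C)CO[Si](C)(C)C(C)(C)C | intermediate
5 | (5E)-7-(tert-butyldimethylsilyloxy)-6-methylhepta-1,5-dien-2-yl trifluoromethanesulfonate | C=C(OS(=O)(=O)C(F)(F)F)CC/C=C(\C)CO[Si](C)(C)C(C)(C)C | intermediate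
6 | 4-bromo-3,5-dihydroxybenzoic acid | OC(=O)c1cc(O)c(Br)c(O)c1 | starting material
7 | tert-butyl 4-bromo-3,5-dihydroxybenzoate | CC(C)(C)OC(=O)c1cc(O)c(Br)c(O)c1 | intermediate
8 | tert-butyl 4-bromo-3-hydroxy-5-(triisopropylsilyloxy)benzoate | CC(C)(C)OC(=O)c1cc(O)c(Br)c(O[Si](C(C)C)(C(C)C)C(C)C)c1 | intermediate
9 | 2-[(5E)-7-(TBSO)-6-methylhepta-1,5-dien-2-yl]-4,4,5,5-tetramethyl-1,3,2-dioxaborolane (not isolated) | C=C(B1OC(C)(C)C(C)(C)O1)CC/C=C(\C)CO[Si](C)(C)C(C)(C)C | intermediate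
10 | tert-butyl 4-[(5E)-7-(TBSO)-6-methylhepta-1,5-dien-2-yl]-3-hydroxy-5-(TIPSO)benzoate | CC(C)(C)OC(=O)c1cc(O)c(C(=C)CC/C=C(\C)CO[Si](C)(C)C(C)(C)C)c(O[Si](C(C)C)(C(C)C)C(C)C)c1 | intermediate
11 | aryl pinacol borate (ArO–Bpin) of boronate 12, (2S,5E) (not isolated) | CC(C)(C)OC(=O)c1cc(OB2OC(C)(C)C(C)(C)O2)c(c(O[Si](C(C)C)(C(C)C)C(C)C)c1)[C@@H](CB3OC(C)(C)C(C)(C)O3)CC/C=C(\C)CO[Si](C)(C)C(C)(C)C | intermediate
12 | tert-butyl 4-[(2S,5E)-7-(TBSO)-6-methyl-1-(Bpin)hept-5-en-2-yl]-3-hydroxy-5-(TIPSO)benzoate | CC(C)(C)OC(=O)c1cc(O)c(c(O[Si](C(C)C)(C(C)C)C(C)C)c1)[C@@H](CB2OC(C)(C)C(C)(C)O2)CC/C=C(\C)CO[Si](C)(C)C(C)(C)C | intermediate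
13 | acetoxy(phenyl)-λ3-iodanyl ether of phenol 12 (not isolated) | CC(C)(C)OC(=O)c1cc(OI(OC(C)=O)c2ccccc2)c(c(O[Si](C(C)C)(C(C)C)C(C)C)c1)[C@@H](CB3OC(C)(C)C(C)(C)O3)CC/C=C(\C)CO[Si](C)(C)C(C)(C)C | intermediate
14 | tert-butyl 13-(TBSO)-12-(Bpin)-10,11-dioxocedr-8-en-15-oate; C12 syn to C11, H5 endo, C14 methyl exo, C13 endo; centres arranged in space as in 25 | C[C@@]1(CO[Si](C)(C)C(C)(C)C)[C@H]2C(=O)[C@@]3(C(=O)C=C2C(=O)OC(C)(C)C)[C@@H](CB4OC(C)(C)C(C)(C)O4)CC[C@@H]13 | intermediate
15 | C11 N-tosylhydrazone of 14 (not isolated) | C[C@@]1(CO[Si](C)(C)C(C)(C)C)[C@H]2C(=NNS(=O)(=O)c4ccc(C)cc4)[C@@]3(C(=O)C=C2C(=O)OC(C)(C)C)[C@@H](CB5OC(C)(C)C(C)(C)O5)CC[C@@H]13 | intermediate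
16 | tert-butyl 13-(TBSO)-12-(Bpin)-10-oxocedr-8-en-15-oate | C[C@@]1(CO[Si](C)(C)C(C)(C)C)[C@H]2C[C@@]3(C(=O)C=C2C(=O)OC(C)(C)C)[C@@H](CB4OC(C)(C)C(C)(C)O4)CC[C@@H]13 | intermediate
17 | tert-butyl 10-endo-hydroxy-13-(TBSO)-12-(Bpin)cedr-8-en-15-oate | C[C@@]1(CO[Si](C)(C)C(C)(C)C)[C@H]2C[C@@]3([C@@H](O)C=C2C(=O)OC(C)(C)C)[C@@H](CB4OC(C)(C)C(C)(C)O4)CC[C@@H]13 | intermediate
18 | dec-9-enoic acid | C=CCCCCCCCC(=O)O | starting material
19 | dec-9-enoic 2,4,6-trichlorobenzoic anhydride (not isolated) | C=CCCCCCCCC(=O)OC(=O)c1c(Cl)cc(Cl)cc1Cl | intermediate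
20 | tert-butyl 10-endo-(dec-9-enoyloxy)-13-(TBSO)-12-(Bpin)cedr-8-en-15-oate | C[C@@]1(CO[Si](C)(C)C(C)(C)C)[C@H]2C[C@@]3([C@@H](OC(=O)CCCCCCCC=C)C=C2C(=O)OC(C)(C)C)[C@@H](CB4OC(C)(C)C(C)(C)O4)CC[C@@H]13 | intermediate
21 | tert-butyl 10-endo-(dec-9-enoyloxy)-12-hydroxy-13-(TBSO)cedr-8-en-15-oate | C[C@@]1(CO[Si](C)(C)C(C)(C)C)[C@H]2C[C@@]3([C@@H](OC(=O)CCCCCCCC=C)C=C2C(=O)OC(C)(C)C)[C@@H](CO)CC[C@@H]13 | intermediate
22 | tert-butyl 10-endo-(dec-9-enoyloxy)-12-oxo-13-(TBSO)cedr-8-en-15-oate | C[C@@]1(CO[Si](C)(C)C(C)(C)C)[C@H]2C[C@@]3([C@@H](OC(=O)CCCCCCCC=C)C=C2C(=O)OC(C)(C)C)[C@@H](C=O)CC[C@@H]13 | intermediate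
23 | oct-7-en-1-ol | C=CCCCCCCO | starting material
24 | tert-butyl 10-endo-[(9Z)-16-hydroxyhexadec-9-enoyloxy]-12-oxo-13-(TBSO)cedr-8-en-15-oate | C[C@@]1(CO[Si](C)(C)C(C)(C)C)[C@H]2C[C@@]3([C@@H](OC(=O)CCCCCCC/C=C\CCCCCCO)C=C2C(=O)OC(C)(C)C)[C@@H](C=O)CC[C@@H]13 | intermediate
25 | CNP0148862.2, (1S,2S,5S,6S,7R,10S)-10-[(9Z)-16-hydroxyhexadec-9-enoyloxy]-13-hydroxy-12-oxocedr-8-en-15-oic acid | C[C@@]1(CO)[C@H]2C[C@@]3([C@@H](OC(=O)CCCCCCC/C=C\CCCCCCO)C=C2C(=O)O)[C@@H](C=O)CC[C@@H]13 | target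

## Step count and weak points
Total step count: 15.

Longest linear sequence: 13 (steps 1, 2, 3, 6, 7, 8, 9, 10, 11, 12, 13, 14, 15).

**Step 8 (key [5+2]).**
- Risks:
  - The ester lowers the oxidisability of the phenol.
  - Loss of the benzylic proton to give an ortho-quinone methide, or capture of the C6 cation by oxygen, can compete with ring closure.
  - A long-lived C6 cation could scramble C6.
  - The face selectivity rests only on the size of the OTIPS group.
- Fallback: separate the oxidation from the C–C bond formation. Setting out from 12, Wessely acetoxylation with Pb(OAc)4 in CH2Cl2 at 0 °C puts an acetate on C1. This gives the isolable ortho-quinol acetate F3 as a mixture of C1 epimers. BF3·OEt2 or TMSOTf in CH2Cl2 at −78 °C then ionises the tertiary acetate under non-oxidising, aprotic conditions. The same electrophilic C1 is closed by the alkene, and the sequence comes back to the route at 14.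

**Step 9 (removal of the C11 carbonyl).**
- Risks:
  - The non-enolisable 1,3-diketone can open by retro-Claisen cleavage.
  - The doubly activated C8=C9 bond can take up the hydrazide.
  - The hindered ketone may condense slowly.
- Fallback: go through the alcohol and a radical. Setting out from 14, LiAlH(Ot-Bu)3 (1 equiv, THF, −78 °C) reduces only the strained bridge ketone, from the side of the C8–C10 bridge, to the 11-hydroxy enone F4. 1,1'-Thiocarbonyldiimidazole with DMAP gives the imidazolylthiocarbonate F5. Bu3SnH with AIBN in toluene at 80 °C (Barton–McCombie deoxygenation) replaces the C11–O bond by C–H, and the sequence comes back to the route at 16.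

**Step 7 (asymmetric hydroboration).**
- Risk: the alkene carries a doubly ortho-substituted aryl group and a free phenol, so rate and enantioselectivity may both fall short.
- Fallback: resolution instead of asymmetric catalysis. Setting out from 10, achiral copper-catalysed protoboration (CuCl, Xantphos, catalytic KOt-Bu, B2pin2, MeOH, THF) gives the racemic boronate F1 without touching the phenol. Preparative SFC on a chiral amylose phase separates the wanted enantiomer from the (R)-boronate F2, and the sequence comes back to the route at 12.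

## Further compounds
F1 | step 7 | racemic tert-butyl 4-[(5E)-7-(TBSO)-6-methyl-1-(Bpin)hept-5-en-2-yl]-3-hydroxy-5-(TIPSO)benzoate | CC(C)(C)OC(=O)c1cc(O)c(c(O[Si](C(C)C)(C(C)C)C(C)C)c1)C(CB2OC(C)(C)C(C)(C)O2)CC/C=C(\C)CO[Si](C)(C)C(C)(C)C
F2 | step 7 | tert-butyl 4-[(2R,5E)-7-(TBSO)-6-methyl-1-(Bpin)hept-5-en-2-yl]-3-hydroxy-5-(TIPSO)benzoate | CC(C)(C)OC(=O)c1cc(O)c(c(O[Si](C(C)C)(C(C)C)C(C)C)c1)[C@H](CB2OC(C)(C)C(C)(C)O2)CC/C=C(\C)CO[Si](C)(C)C(C)(C)C
F3 | step 8 | tert-butyl 4-acetoxy-4-[(2S,5E)-7-(TBSO)-6-methyl-1-(Bpin)hept-5-en-2-yl]-3-oxo-5-(TIPSO)cyclohexa-1,5-diene-1-carboxylate (ortho-quinol acetate, both C4 epimers) | CC(C)(C)OC(=O)C1=CC(=O)C(OC(C)=O)(C(O[Si](C(C)C)(C(C)C)C(C)C)=C1)[C@@H](CB2OC(C)(C)C(C)(C)O2)CC/C=C(\C)CO[Si](C)(C)C(C)(C)C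
F4 | step 9 | tert-butyl 11-hydroxy-13-(TBSO)-12-(Bpin)-10-oxocedr-8-en-15-oate (OH on the side of the C5–C6 bridge) | C[C@@]1(CO[Si](C)(C)C(C)(C)C)[C@H]2[C@@H](O)[C@@]3(C(=O)C=C2C(=O)OC(C)(C)C)[C@@H](CB4OC(C)(C)C(C)(C)O4)CC[C@@H]13
F5 | step 9 | tert-butyl 11-(imidazol-1-ylthiocarbonyloxy)-13-(TBSO)-12-(Bpin)-10-oxocedr-8-en-15-oate | C[C@@]1(CO[Si](C)(C)C(C)(C)C)[C@H]2[C@@H](OC(=S)n4ccnc4)[C@@]3(C(=O)C=C2C(=O)OC(C)(C)C)[C@@H](CB5OC(C)(C)C(C)(C)O5)CC[C@@H]13
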